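With the cyclohexene numbered C1 (methyl-bearing alkene carbon), C2, C3, C4 (acyloxy carbon), C5 (CMe2), C6 and C7 (the CH2O carbon on C6), the feature exploited is the cis pair C4–O and C6–C7 across quaternary C5: it is read as a bridged lactone, hence as the Baeyer–Villiger product of a cyclobutanone whose carbonyl carbon C7 spans C4 and C6, a one-carbon bridge that can only be cis. That bicyclo[3.1.1]heptenone is cut at C7–C4 and C6–C5: one crossed intramolecular [2+2] cycloaddition of a chiral vinylketeniminium ion closes the cyclohexene and the cyclobutane and sets both stereocentres. Its precursor is acyclic: the (2E)-geranic amide of twofold-symmetric (2R,5R)-2,5-dimethylpyrrolidine.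

Key step: step 2

Assumption: the (2R,5R)-amine is taken to lead to the (1S,5R)-ketone of step 2 (steric model in that step); if the induction proves opposite, the (2S,5S)-amine is used in the same steps.

Remark: the bicyclic ketone of step 2 is a β,γ-unsaturated cyclobutanone that can lose optical purity through reversible vinylketene formation in light or on heating, so it is kept dark and cool and oxidised without storage.

Step 1
Reactants: 1 (2E)-geranic acid; 2 (2R,5R)-2,5-dimethylpyrrolidine
Product: 4 (2E)-1-[(2R,5R)-2,5-dimethylpyrrolidin-1-yl]-3,7-dimethylocta-2,6-dien-1-one, via geranoyl chloride 3 (not isolated)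
Conditions: (COCl)2, DMF (cat.), CH2Cl2, 0 °C to rt; evaporate; then 2, 2 M NaOH (aq), CH2Cl2, 0 °C; chromatography
Reagents that add atoms: none
Why: Chlorination of the acid through the Vilsmeier-type chloroiminium salt and Schotten–Baumann N-acylation of the hindered secondary amine should give the amide, the biphasic hydroxide avoiding the vinylketene pathway that could scramble the alkene and chromatography removing any (2Z) isomer, so that C2 lies trans to the carbonyl group as the key step requires; no stereocentre is formed.

Step 2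
Reactants: 4 (2E)-1-[(2R,5R)-2,5-dimethylpyrrolidin-1-yl]-3,7-dimethylocta-2,6-dien-1-one
Product: 7 chrysanthenone [(1S,5R)-2,7,7-trimethylbicyclo[3.1.1]hept-2-en-6-one], via vinylketeniminium triflate 5 (not isolated), via bicyclic iminium triflate 6 (not isolated)
Conditions: Tf2O, 2,4,6-collidine, ClCH2CH2Cl, −20 °C to 70 °C, dark; then H2O, NaHCO3, 40 °C
Reagents that add atoms: water, O
Why: Proposed new method: Tf2O converts the amide into an O-triflyl iminium ion, collidine removes a γ-proton from C2 and triflate leaves to give vinylketeniminium ion 5, whose central carbon C7 is attacked by the prenyl alkene at C4 while the enamine carbon C6 closes onto the developing tertiary cation C5, and water finally hydrolyses cyclobutaniminium ion 6 to the ketone and frees the amine. The closest known reaction types are the thermal intramolecular vinylketene–alkene [2+2] cycloaddition of geranoyl chloride, which gives this ring system as a racemate, and the enantioselective keteniminium–alkene [2+2] cycloaddition of saturated amides of twofold-symmetric 2,5-dimethylpyrrolidine; a vinylketeniminium ion generated by γ-deprotonation has not been used in this way. The six-membered ring C7–C6–C1=C2–C3–C4 closes by a 6-exo attack of the C4=C5 alkene on the digonal carbon C7 (Markovnikov, charge at C5), and the cyclobutane C7–C4–C5–C6, which at the same time completes the cyclohexene C1–C6, closes by attack of the endocyclic enamine carbon C6 on the exocyclic cation C5, so that the cycloaddition is crossed and not fused. C4 is set in the first bond formation under control of the auxiliary, since the ring methyl group that lies on the alkene side of the C7=N+ unit should force the CMe2 terminus C5 to the opposite side, and C6 is then fixed by the ring because a one-carbon bridge can span C4 and C6 only cis. The step needs proton loss from C2 and not from the C1 methyl group, with C6 and C3 cis on the new alkene, which the (2E) geometry of 4 favours by placing C2 trans to the bulky iminium group and the methyl group cis to it, while reversible proton transfer through collidinium triflate lets the dienyl isomer that cannot cyclise return; it also needs crossed regiochemistry, secured by the trisubstituted alkene, and facial selectivity, secured only by the auxiliary.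

Step 3
Reactants: 7 chrysanthenone
Product: 9 epoxy lactone [2,3-epoxy-2,8,8-trimethyl-6-oxabicyclo[3.2.1]octan-7-one], via chrysanthenone epoxide 8 (not isolated)
Conditions: DMDO, acetone, 0 °C, dark; evaporate; then mCPBA, NaHCO3, CH2Cl2, 0 °C to rt
Reagents that add atoms: dimethyldioxirane (DMDO), CC1(C)OO1; 3-chloroperoxybenzoic acid (mCPBA), OOC(=O)c1cccc(Cl)c1
Why: The neutral dioxirane, which does not effect Baeyer–Villiger oxidation, should epoxidise the trisubstituted alkene on the face away from the CMe2 bridge and so remove the light-sensitive β,γ-enone, after which Baeyer–Villiger oxidation of the strained cyclobutanone should insert oxygen at bridgehead C4 with retention, because C6 carries the electron-withdrawing epoxide carbon and migrates less readily.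

Step 4
Reactants: 9 epoxy lactone
Product: 10 (1S,5R)-2,8,8-trimethyl-6-oxabicyclo[3.2.1]oct-2-en-7-one
Conditions: Re2O7 (cat.), P(OPh)3, toluene, 100 °C
Reagents that add atoms: none
Why: Rhenium-catalysed oxygen-atom transfer from the epoxide to the phosphite (epoxide deoxygenation) should return the C1=C2 alkene under neutral conditions that leave the lactone alone, the two epoxide stereocentres disappearing and C6 being unable to epimerise because the lactone bridge must stay cis.

Step 5
Reactants: 10 (1S,5R)-2,8,8-trimethyl-6-oxabicyclo[3.2.1]oct-2-en-7-one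
Product: 11 (1R,5S)-5-(hydroxymethyl)-4,6,6-trimethylcyclohex-3-en-1-ol
Conditions: LiAlH4, THF, 0 °C to rt; then H2O, 15% NaOH (aq), H2O
Reagents that add atoms: none
Why: Hydride reduction of the lactone should give the primary alcohol at C7 and the secondary alcohol at C4 without touching either stereocentre or the alkene, so that the cis relation inherited from the bicycle is kept.

Step 6
Reactants: 11 (1R,5S)-5-(hydroxymethyl)-4,6,6-trimethylcyclohex-3-en-1-ol; 12 isovaleryl chloride
Product: 15 (1R,5S)-5-(hydroxymethyl)-4,6,6-trimethylcyclohex-3-en-1-yl 3-methylbutanoate, via triethylsilyl ether 13 (not isolated), via silyl ether ester 14 (not isolated)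
Conditions: Et3SiCl, pyridine, CH2Cl2, −40 °C; then 12, DMAP, 0 °C to rt; then 1 M HCl (aq), THF, rt
Reagents that add atoms: none
Why: Transient silyl protection should work because the primary hydroxyl is silylated far faster than the neopentyl-type secondary one, DMAP-catalysed acylation then esterifies the C4 hydroxyl with retention, and dilute acid removes the labile primary silyl ether, which avoids carrying a free cis-1,4-diol (prone to cyclise to a bridged ether) into the etherification.

Step 7
Reactants: 15 (1R,5S)-5-(hydroxymethyl)-4,6,6-trimethylcyclohex-3-en-1-yl 3-methylbutanoate; 16 umbelliferone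
Product: 17 (1R,5S)-4,6,6-trimethyl-5-{[(2-oxo-2H-chromen-7-yl)oxy]methyl}cyclohex-3-en-1-yl 3-methylbutanoate (target)
Conditions: PPh3, DIAD, THF, 0 °C to rt
Reagents that add atoms: none
Why: Mitsunobu etherification should join the primary carbon C7 to the acidic 7-hydroxyl of umbelliferone by SN2 displacement of the alkoxyphosphonium group, with no stereocentre involved and the C4 ester inert.

Compound list
1 | (2E)-geranic acid [(2E)-3,7-dimethylocta-2,6-dienoic acid] | CC(C)=CCC/C(C)=C/C(=O)O | starting material
2 | (2R,5R)-2,5-dimethylpyrrolidine (trans) | C[C@@H]1CC[C@@H](C)N1 | starting material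
3 | (2E)-geranoyl chloride | CC(C)=CCC/C(C)=C/C(=O)Cl | intermediate (not isolated)
4 | (2E)-1-[(2R,5R)-2,5-dimethylpyrrolidin-1-yl]-3,7-dimethylocta-2,6-dien-1-one | C[C@@H]1CC[C@@H](C)N1C(=O)/C=C(\C)CCC=C(C)C | intermediate
5 | (2R,5R)-1-[(3Z)-3,7-dimethylocta-1,3,6-trien-1-ylidene]-2,5-dimethylpyrrolidin-1-ium triflate (C6 and C3 cis on C1=C2) | C[C@@H]1CC[C@@H](C)[N+]1=C=C/C(C)=C\CC=C(C)C.[O-]S(=O)(=O)C(F)(F)F | intermediate (not isolated)
6 | (2R,5R)-2,5-dimethyl-1-[(1S,5R)-2,7,7-trimethylbicyclo[3.1.1]hept-2-en-6-ylidene]pyrrolidin-1-ium triflate | CC1=CC[C@@H]2C(C)(C)[C@H]1C2=[N+]1[C@H](C)CC[C@H]1C.[O-]S(=O)(=O)C(F)(F)F | intermediate (not isolated)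
7 | chrysanthenone, (1S,5R)-2,7,7-trimethylbicyclo[3.1.1]hept-2-en-6-one | CC1=CC[C@@H]2C(C)(C)[C@H]1C2=O | intermediate
8 | chrysanthenone epoxide, 2,3-epoxy-2,7,7-trimethylbicyclo[3.1.1]heptan-6-one; bridgeheads as in 7, epoxide oxygen on the face of the carbonyl bridge, anti to CMe2 | C[C@]12O[C@H]1C[C@@H]3C(C)(C)[C@H]2C3=O | intermediate (not isolated)
9 | 2,3-epoxy-2,8,8-trimethyl-6-oxabicyclo[3.2.1]octan-7-one; lactone oxygen on C4, bridgeheads as in 7, epoxide oxygen on the face of the lactone bridge | C[C@]12O[C@H]1C[C@@H]3C(C)(C)[C@H]2C(=O)O3 | intermediate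
10 | (1S,5R)-2,8,8-trimethyl-6-oxabicyclo[3.2.1]oct-2-en-7-one | CC1=CC[C@@H]2C(C)(C)[C@H]1C(=O)O2 | intermediate
11 | (1R,5S)-5-(hydroxymethyl)-4,6,6-trimethylcyclohex-3-en-1-ol (cis) | CC1=CC[C@@H](O)C(C)(C)[C@H]1CO | intermediate
12 | isovaleryl chloride (3-methylbutanoyl chloride) | CC(C)CC(=O)Cl | starting material
13 | (1R,5S)-4,6,6-trimethyl-5-{[(triethylsilyl)oxy]methyl}cyclohex-3-en-1-ol | CC1=CC[C@@H](O)C(C)(C)[C@H]1CO[Si](CC)(CC)CC | intermediate (not isolated)
14 | (1R,5S)-4,6,6-trimethyl-5-{[(triethylsilyl)oxy]methyl}cyclohex-3-en-1-yl 3-methylbutanoate | CC1=CC[C@@H](OC(=O)CC(C)C)C(C)(C)[C@H]1CO[Si](CC)(CC)CC | intermediate (not isolated)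
15 | (1R,5S)-5-(hydroxymethyl)-4,6,6-trimethylcyclohex-3-en-1-yl 3-methylbutanoate | CC1=CC[C@@H](OC(=O)CC(C)C)C(C)(C)[C@H]1CO | intermediate
16 | umbelliferone (7-hydroxy-2H-chromen-2-one) | O=c1ccc2ccc(O)cc2o1 | starting material
17 | (1R,5S)-4,6,6-trimethyl-5-{[(2-oxo-2H-chromen-7-yl)oxy]methyl}cyclohex-3-en-1-yl 3-methylbutanoate (CNP0266015.1) | CC1=CC[C@@H](OC(=O)CC(C)C)C(C)(C)[C@H]1COc1ccc2ccc(=O)oc2c1 | target

Total step count: 7. Longest linear sequence: 7 steps (from geranic acid 1).

Steps most likely to fail

Step 2 (new method). What may go wrong: loss of a proton from the C1 methyl group instead of C2 (leading to the 2-methylidene isomer), sluggish ring closure of the unsaturated keteniminium ion, or weak facial control by the auxiliary. The fallback uses known chemistry only; it sets out from geranoyl chloride 3 and comes back to the route at diol 11. Heating 3 with Et3N in toluene generates the vinylketene, whose intramolecular [2+2] cycloaddition should give racemic 7,7-dimethyl-2-methylidenebicyclo[3.1.1]heptan-6-one F1 together with racemic chrysanthenone F2. F1 is isomerised to F2 with catalytic RhCl3·3H2O in EtOH. F2 is taken through the conditions of steps 3 to 5 by way of racemic chrysanthenone epoxide F3 (not isolated), racemic epoxy lactone F4 and racemic lactone F5 to racemic diol F6. Acylation of the primary hydroxyl of F6 with (1S)-camphanic chloride (pyridine, CH2Cl2, 0 °C) gives the camphanate of the (1R,5S)-diol F7 and the camphanate of the (1S,5R)-diol F8. These are separated by chromatography or crystallisation, and methanolysis of F7 (K2CO3, MeOH) returns 11.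

Step 3. What may go wrong: oxygen insertion on the epoxide side (migration of C6 instead of C4), or acid-induced opening of the strained tertiary epoxide before the ring has expanded. The fallback sets out from 7 and comes back at lactone 10, so that step 4 is bypassed as well. Catalytic OsO4 with N-methylmorpholine N-oxide (acetone/H2O) should dihydroxylate 7 from the face away from the CMe2 bridge to the cis-diol ketone F9. Its hydroxylated carbons are acid-stable and deactivate C6 at least as much as the epoxide. Buffered mCPBA then gives the diol lactone F10, 1,1'-thiocarbonyldiimidazole (toluene, 80 °C) closes the cyclic thiocarbonate F11, and Corey–Winter elimination with P(OMe)3 (110 °C) restores the alkene to give 10.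

Step 7. What may go wrong: slow displacement at the β-branched carbon C7, so that the alkoxyphosphonium intermediate is diverted to alkylation of the hydrazide or decomposes. The fallback sets out from 15 and comes back at target 17. Tf2O and 2,6-lutidine (CH2Cl2, −78 °C) convert 15 into the primary triflate F12, which alkylates umbelliferone 16 as its cesium salt (Cs2CO3, DMF, 0 °C to rt) in a Williamson-type SN2 reaction.

Further compounds
F1 | step 2 | racemic 7,7-dimethyl-2-methylidenebicyclo[3.1.1]heptan-6-one | C=C1CC[C@@H]2C(C)(C)[C@H]1C2=O.C=C1CC[C@H]2C(C)(C)[C@@H]1C2=O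
F2 | step 2 | racemic chrysanthenone | CC1=CC[C@@H]2C(C)(C)[C@H]1C2=O.CC1=CC[C@H]2C(C)(C)[C@@H]1C2=O
F3 | step 2 | racemic chrysanthenone epoxide (relative configuration as in 8) | C[C@]12O[C@H]1C[C@@H]3C(C)(C)[C@H]2C3=O.C[C@@]12O[C@@H]1C[C@H]3C(C)(C)[C@@H]2C3=O
F4 | step 2 | racemic epoxy lactone (relative configuration as in 9) | C[C@]12O[C@H]1C[C@@H]3C(C)(C)[C@H]2C(=O)O3.C[C@@]12O[C@@H]1C[C@H]3C(C)(C)[C@@H]2C(=O)O3
F5 | step 2 | racemic 2,8,8-trimethyl-6-oxabicyclo[3.2.1]oct-2-en-7-one | CC1=CC[C@@H]2C(C)(C)[C@H]1C(=O)O2.CC1=CC[C@H]2C(C)(C)[C@@H]1C(=O)O2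
F6 | step 2 | racemic cis-5-(hydroxymethyl)-4,6,6-trimethylcyclohex-3-en-1-ol | CC1=CC[C@@H](O)C(C)(C)[C@H]1CO.CC1=CC[C@H](O)C(C)(C)[C@@H]1CO
F7 | step 2 | [(1S,5R)-5-hydroxy-2,6,6-trimethylcyclohex-2-en-1-yl]methyl (1S,4R)-4,7,7-trimethyl-3-oxo-2-oxabicyclo[2.2.1]heptane-1-carboxylate (camphanate of 11) | CC1=CC[C@@H](O)C(C)(C)[C@H]1COC(=O)[C@@]12CC[C@@](C)(C(=O)O1)C2(C)C
F8 | step 2 | [(1R,5S)-5-hydroxy-2,6,6-trimethylcyclohex-2-en-1-yl]methyl (1S,4R)-4,7,7-trimethyl-3-oxo-2-oxabicyclo[2.2.1]heptane-1-carboxylate (camphanate of the enantiomer of 11) | CC1=CC[C@H](O)C(C)(C)[C@@H]1COC(=O)[C@@]12CC[C@@](C)(C(=O)O1)C2(C)C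
F9 | step 3 | 2,3-dihydroxy-2,7,7-trimethylbicyclo[3.1.1]heptan-6-one, bridgeheads as in 7, both hydroxyls on the face of the carbonyl bridge | C[C@]1(O)[C@@H](O)C[C@@H]2C(C)(C)[C@H]1C2=O
F10 | step 3 | 2,3-dihydroxy-2,8,8-trimethyl-6-oxabicyclo[3.2.1]octan-7-one, hydroxyls on the face of the lactone bridge | C[C@]1(O)[C@@H](O)C[C@@H]2C(C)(C)[C@H]1C(=O)O2
F11 | step 3 | cyclic 2,3-thiocarbonate of F10 | C[C@]12OC(=S)O[C@H]1C[C@@H]3C(C)(C)[C@H]2C(=O)O3
F12 | step 7 | (1R,5S)-4,6,6-trimethyl-5-{[(trifluoromethanesulfonyl)oxy]methyl}cyclohex-3-en-1-yl 3-methylbutanoate | CC1=CC[C@@H](OC(=O)CC(C)C)C(C)(C)[C@H]1COS(=O)(=O)C(F)(F)F
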